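**Strategy.** The dihydropyran is disconnected last to (−)-β-caryophyllene and the exo-methylene triketone from norflavesone (hetero-Diels–Alder). Caryophyllene's nine-membered ring is never closed as such: the 1,5-relationship between C8 (the methylene-bearing carbon, a masked ketone) and the C4=C5 olefin is a Claisen retron. A seven-membered lactone (O, C8, C9, C1, C2, C3, C4; C4 carrying methyl and vinyl) fused to the dimethylcyclobutane is methylenated, and the [3,3] shift forms C6–C7, breaks the temporary C4–O bond and enlarges the ring by two carbons to the cyclononenone in one operation. The Z olefin it imposes is inverted to E via its epoxide.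

Key step: step 5

Remarks: atoms are numbered as in caryophyllane (C1 and C9 are the cyclobutane ring-fusion carbons, C1 next to CMe2; C4 carries the methyl, C8 the exocyclic methylene). The C4 epimers of 8–10 and both cis-epoxide face isomers of 14 converge, so one is drawn. 2,4,6-Trihydroxyisobutyrophenone 18 is assumed to be a catalogue compound.

Step 1
Reactants: 1 cyclohex-2-en-1-one; 2 2-methylpropene (isobutene)
Product: 3 (1R,6R)-7,7-dimethylbicyclo[4.2.0]octan-2-one
Conditions: 2 (excess), diphenylprolinol-derived B-(2,4,6-trifluorophenyl)oxazaborolidine·AlBr3 (50 mol %, antipode chosen for 6R), CH2Cl2, −75 °C, hν 366 nm; then basic Al2O3, rt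
Reagents that add atoms: none
Why: Chiral-Lewis-acid-catalysed enone–alkene [2+2] photocycloaddition, in which the complexed enone is excited selectively and adds isobutene head-to-tail on the face left open by the oxazaborolidine, setting C6 (the later C1) as R; the alumina treatment epimerises any trans-fused adduct at C1 to the cis ring fusion.

Step 2
Reactants: 3 (1R,6R)-7,7-dimethylbicyclo[4.2.0]octan-2-one; 4 acetaldehyde
Product: 7 (1R,6R,E)-3-ethylidene-7,7-dimethylbicyclo[4.2.0]octan-2-one, via lithium aldolate 5 (not isolated), via mesylate 6 (not isolated)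
Conditions: LDA, THF, −78 °C; 4; then MsCl, −78 → 0 °C; then DBU, rt
Reagents that add atoms: none
Why: Kinetic deprotonation at the C3 methylene (not the ring-fusion methine), directed aldol addition, mesylation and E1cB elimination amount to an aldol condensation giving the conjugated E-ethylidene ketone; the stereocentres of 5 and 6 are destroyed in the elimination.

Step 3
Reactants: 7 (1R,6R,E)-3-ethylidene-7,7-dimethylbicyclo[4.2.0]octan-2-one
Product: 8 (1R,6R)-3-ethenyl-3,7,7-trimethylbicyclo[4.2.0]octan-2-one
Conditions: KOtBu, THF, 0 °C; MeI, 0 °C → rt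
Reagents that add atoms: iodomethane, CI
Why: Deconjugative α-alkylation, in which equilibrating base forms the linear dienolate by γ-deprotonation of the ethylidene methyl and methylation occurs at the α-carbon; the configuration of the new quaternary centre is irrelevant because this carbon (C4) becomes sp2 in step 5.

Step 4
Reactants: 8 (1R,6R)-3-ethenyl-3,7,7-trimethylbicyclo[4.2.0]octan-2-one
Product: 9 (1R,7R)-4-ethenyl-4,8,8-trimethyl-3-oxabicyclo[5.2.0]nonan-2-one
Conditions: mCPBA, NaHCO3, CH2Cl2, 0 °C → rt
Reagents that add atoms: mCPBA, O=C(OO)c1cccc(Cl)c1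
Why: Baeyer–Villiger oxidation with migration (retention) of the tertiary allylic carbon in preference to the secondary cyclobutyl carbon, which places the ring oxygen on C4; the monosubstituted vinyl group should be epoxidised far more slowly.

Step 5
Reactants: 9 (1R,7R)-4-ethenyl-4,8,8-trimethyl-3-oxabicyclo[5.2.0]nonan-2-one
Product: 11 (1R,9R,Z)-6,10,10-trimethylbicyclo[7.2.0]undec-5-en-2-one, via enol ether 10 (not isolated)
Conditions: Cp2TiMe2, toluene, 75 °C, dark; then base-washed sealed tube, 170 °C
Reagents that add atoms: dimethyltitanocene Cp2TiMe2, C[Ti](C)(C1C=CC=C1)C1C=CC=C1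
Why: Cp2TiMe2 loses methane to Cp2Ti=CH2, which methylenates the lactone carbonyl through an oxatitanacyclobutane to the 2-methyleneoxepane 10, and on further heating the allyl vinyl ether C7=C8–O–C4–C5=C6 undergoes a concerted [3,3]-sigmatropic (Claisen) shift that forms C6–C7, breaks the temporary C4–O bond and turns C8 into the ketone. The closest known reaction type is the methylenation/Claisen ring enlargement of 6-vinyl δ-lactones to cyclooct-4-enones and of vinyl-substituted cyclic ketene acetals to eight- and nine-membered lactones. The nine-membered carbocycle is not closed by an exo or endo cyclisation but arises by two-atom enlargement of the seven-membered oxacycle: the exocyclic CH2 and both vinyl carbons enter the ring while oxygen is expelled as the carbonyl oxygen, through a bridged six-centre transition state. No stereocentre is created; C4 is destroyed (so both C4 epimers of 9 converge), C1 is untouched, and the olefin is Z because the four-atom bridge C9–C1–C2–C3 must span the two oxygen-bound termini on one side of the pericyclic array. The step needs the [3,3] shift to outrun acid-catalysed migration of the exocyclic enol ether double bond and hydrolysis, which base-washed glassware and the neutral titanium reagent should secure; the cis ring fusion at C9 does not matter because it is equilibrated in step 6.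

Step 6
Reactants: 11 (1R,9R,Z)-6,10,10-trimethylbicyclo[7.2.0]undec-5-en-2-one
Product: 13 (−)-isocaryophyllene, via trans-fused ketone 12 (not isolated)
Conditions: KOtBu (0.2 equiv), THF, rt; then Ph3P=CH2 (from Ph3PCH3Br and KOtBu), THF, rt → 45 °C
Reagents that add atoms: methyltriphenylphosphonium bromide (delivers CH2 as Ph3P=CH2), C[P+](c1ccccc1)(c1ccccc1)c1ccccc1.[Br-]
Why: Base equilibrates the enolisable ring-fusion centre α to the ketone to the more stable trans-fused ketone 12 (thermodynamic control, C9 becomes S), which a Wittig methylenation converts in the same flask into the exocyclic olefin without touching the Z olefin.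

Step 7
Reactants: 13 (−)-isocaryophyllene
Product: 14 isocaryophyllene 4,5-epoxide (1R,4R,5S,9S)
Conditions: mCPBA (1.0 equiv), CH2Cl2/aq. NaHCO3, 0 °C
Reagents that add atoms: mCPBA, O=C(OO)c1cccc(Cl)c1
Why: Prilezhaev epoxidation should occur at the more electron-rich trisubstituted C4=C5 olefin rather than the 1,1-disubstituted exocyclic one and is stereospecific (cis-epoxide); the face of attack is immaterial since both cis-epoxides lead to the same E olefin in step 8.

Step 8
Reactants: 14 isocaryophyllene 4,5-epoxide (1R,4R,5S,9S)
Product: 17 (−)-β-caryophyllene, via lithium phosphino alkoxide 15 (not isolated), via betaine 16 (not isolated)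
Conditions: LiPPh2, THF, rt → 50 °C; then MeI, rt
Reagents that add atoms: none
Why: Deoxygenation with inversion of olefin geometry: SN2 opening of the epoxide by diphenylphosphide at the secondary C5 (inversion), P-methylation to the betaine and Wittig-type syn-elimination of methyldiphenylphosphine oxide should give the E olefin stereospecifically from the cis-epoxide.

Step 9
Reactants: 18 2-methyl-1-(2,4,6-trihydroxyphenyl)propan-1-one
Product: 19 norflavesone
Conditions: NaOMe, MeOH, MeI (3 equiv), 0 °C → rt
Reagents that add atoms: iodomethane, CI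
Why: Dearomatising C-methylation of the acylphloroglucinol enolates at the two free ring carbons, limited to three methyl groups by stoichiometry (the di- and tetramethyl congeners are removed by chromatography); no configurationally stable stereocentre results.

Step 10
Reactants: 17 (−)-β-caryophyllene; 19 norflavesone
Product: 21 target compound CNP0497637.2, via exo-methylene triketone 20 (not isolated)
Conditions: 19 (1.5 equiv), TEMPO, Ag2O, CH2Cl2, rt
Reagents that add atoms: none
Why: Oxidative dehydrogenation of the ring methyl of enolised 19 by Ag2O/TEMPO gives the electron-poor 1-oxadiene 20, which adds to the strained E C4=C5 olefin (not the exocyclic one) in an inverse-electron-demand hetero-Diels–Alder reaction with O to the more substituted C4 and CH2 to C5 through the carbonyl next to CMe2; suprafacial addition fixes the trans relation of the C4 methyl and C5 hydrogen, and attack on the exposed face of the predominant ring conformer (the face that gives natural caryophyllene oxide, dictated by the C1/C9 ring fusion) should give 4R,5S as the major, separable diastereomer.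

**Compound list**

1 | cyclohex-2-en-1-one | O=C1C=CCCC1 | starting material
2 | 2-methylpropene (isobutene) | C=C(C)C | starting material
3 | (1R,6R)-7,7-dimethylbicyclo[4.2.0]octan-2-one (cis-fused) | O=C1CCC[C@@H]2[C@H]1CC2(C)C | intermediate
4 | acetaldehyde | CC=O | starting material
5 | lithium 1-[(1R,6R)-7,7-dimethyl-2-oxobicyclo[4.2.0]octan-3-yl]ethanolate (diastereomer mixture) | O=C1C(C(C)[O-])CC[C@@H]2[C@H]1CC2(C)C.[Li+] | intermediate
6 | 1-[(1R,6R)-7,7-dimethyl-2-oxobicyclo[4.2.0]octan-3-yl]ethyl methanesulfonate (diastereomer mixture) | O=C1C(C(C)OS(C)(=O)=O)CC[C@@H]2[C@H]1CC2(C)C | intermediate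
7 | (1R,6R,E)-3-ethylidene-7,7-dimethylbicyclo[4.2.0]octan-2-one | O=C1/C(=C/C)CC[C@@H]2[C@H]1CC2(C)C | intermediate
8 | (1R,6R)-3-ethenyl-3,7,7-trimethylbicyclo[4.2.0]octan-2-one (both C3 epimers) | O=C1C(C)(C=C)CC[C@@H]2[C@H]1CC2(C)C | intermediate
9 | (1R,7R)-4-ethenyl-4,8,8-trimethyl-3-oxabicyclo[5.2.0]nonan-2-one (both C4 epimers) | O=C1OC(C)(C=C)CC[C@@H]2[C@H]1CC2(C)C | intermediate
10 | (1R,7R)-4-ethenyl-4,8,8-trimethyl-2-methylidene-3-oxabicyclo[5.2.0]nonane | C=C1OC(C)(C=C)CC[C@@H]2[C@H]1CC2(C)C | intermediate
11 | (1R,9R,Z)-6,10,10-trimethylbicyclo[7.2.0]undec-5-en-2-one (cis-fused; C8 ketone, Z C4=C5 in caryophyllane numbering) | O=C1CC/C=C(/C)CC[C@@H]2[C@H]1CC2(C)C | intermediate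
12 | (1S,9R,Z)-6,10,10-trimethylbicyclo[7.2.0]undec-5-en-2-one (trans-fused) | O=C1CC/C=C(/C)CC[C@@H]2[C@@H]1CC2(C)C | intermediate
13 | (−)-isocaryophyllene, (1R,4Z,9S)-4,11,11-trimethyl-8-methylidenebicyclo[7.2.0]undec-4-ene | C=C1CC/C=C(/C)CC[C@@H]2[C@@H]1CC2(C)C | intermediate
14 | isocaryophyllene 4,5-epoxide, (1R,4R,5S,9S), cis-epoxide | C=C1CC[C@@H]2O[C@]2(C)CC[C@@H]3[C@@H]1CC3(C)C | intermediate
15 | lithium (1R,4R,5R,9S)-5-(diphenylphosphanyl)-4,11,11-trimethyl-8-methylidenebicyclo[7.2.0]undecan-4-olate | C=C1CC[C@@H](P(c2ccccc2)c2ccccc2)[C@](C)([O-])CC[C@@H]2[C@@H]1CC2(C)C.[Li+] | intermediate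
16 | (1R,4R,5R,9S)-4,11,11-trimethyl-8-methylidene-5-[methyl(diphenyl)phosphaniumyl]bicyclo[7.2.0]undecan-4-olate (betaine) | C=C1CC[C@@H]([P+](C)(c2ccccc2)c2ccccc2)[C@](C)([O-])CC[C@@H]2[C@@H]1CC2(C)C | intermediate
17 | (−)-β-caryophyllene, (1R,4E,9S)-4,11,11-trimethyl-8-methylidenebicyclo[7.2.0]undec-4-ene | C=C1CC/C=C(\C)CC[C@@H]2[C@@H]1CC2(C)C | intermediate
18 | 2-methyl-1-(2,4,6-trihydroxyphenyl)propan-1-one (2,4,6-trihydroxyisobutyrophenone) | CC(C)C(=O)c1c(O)cc(O)cc1O | starting material
19 | norflavesone, 3,5-dihydroxy-4,6,6-trimethyl-2-(2-methylpropanoyl)cyclohexa-2,4-dien-1-one (dienol tautomer) | CC(C)C(=O)C1=C(O)C(C)=C(O)C(C)(C)C1=O | intermediate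
20 | 3-hydroxy-6,6-dimethyl-4-methylidene-2-(2-methylpropanoyl)cyclohex-2-ene-1,5-dione | CC(C)C(=O)C1=C(O)C(=C)C(=O)C(C)(C)C1=O | intermediate
21 | CNP0497637.2, the trans-fused chromene adduct of β-caryophyllene (1R,4R,5S,9S) and 20 | C=C1CC[C@H]2CC3=C(O[C@]2(C)CC[C@@H]2[C@@H]1CC2(C)C)C(C)(C)C(=O)C(C(=O)C(C)C)=C3O | target

Total step count: 10. Longest linear sequence: 9 (steps 1–8 and 10).

**Steps most likely to fail**

Step 5. The exocyclic enol ether may isomerise to the endocyclic enol ether or hydrolyse before it rearranges, or the bridged transition state may not be reached below the temperature at which the enol ether decomposes. The fallback sets out from 8 and replaces the Claisen by two separate ring enlargements. Direct irradiation (300 nm, benzene) of the β,γ-unsaturated ketone should cause α-cleavage and recombination at the vinyl terminus (photochemical 1,3-acyl shift) to give the eight-membered enone (1R,8R,Z)-5,9,9-trimethylbicyclo[6.2.0]dec-4-en-2-one F1. One-carbon homologation with trimethylsilyldiazomethane and AlMe3, with migration of the less substituted allylic CH2, would give the α-silyl ketone (1R,9R,Z)-6,10,10-trimethyl-3-(trimethylsilyl)bicyclo[7.2.0]undec-5-en-2-one F2. Protodesilylation with dilute aqueous HCl returns to the route at 11.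

Step 8. Opening of the hindered trisubstituted medium-ring epoxide by the phosphide may be slow, base-induced isomerisation to an allylic alcohol may compete, and the betaine may collapse incompletely. The fallback sets out from 14 and goes through a diol instead. Hydroxide opening at C5 with inversion (KOH, DMSO/H2O, 100 °C) would give (1R,4R,5R,9S)-4,11,11-trimethyl-8-methylidenebicyclo[7.2.0]undecane-4,5-diol F3. 1,1'-Thiocarbonyldiimidazole (DMAP, toluene, reflux) would convert it into the cyclic thiocarbonate of this diol F4. Corey–Winter syn-elimination with 1,3-dimethyl-2-phenyl-1,3,2-diazaphospholidine at 40 °C returns to the route at 17.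

Step 3. Alkylation may proceed through the cross-conjugated enolate at the ring-fusion carbon, or O-alkylation and double alkylation may erode the yield of the quaternary ketone. The fallback sets out from 3 and fixes the site of alkylation with a 1,3-dicarbonyl unit. Formylation (NaH, ethyl formate, THF) would give (1R,6R,Z)-3-(hydroxymethylidene)-7,7-dimethylbicyclo[4.2.0]octan-2-one F5. C-methylation (K2CO3, MeI, acetone) would give (1R,6R)-3,7,7-trimethyl-2-oxobicyclo[4.2.0]octane-3-carbaldehyde F6. Aldehyde-selective Wittig methylenation (Ph3P=CH2, 1 equiv, THF, −78 → 0 °C) returns to the route at 8.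

**Further compounds**

F1 | step 5 | (1R,8R,Z)-5,9,9-trimethylbicyclo[6.2.0]dec-4-en-2-one | O=C1C/C=C(/C)CC[C@@H]2[C@H]1CC2(C)C
F2 | step 5 | (1R,9R,Z)-6,10,10-trimethyl-3-(trimethylsilyl)bicyclo[7.2.0]undec-5-en-2-one | O=C1C([Si](C)(C)C)C/C=C(/C)CC[C@@H]2[C@H]1CC2(C)C
F3 | step 8 | (1R,4R,5R,9S)-4,11,11-trimethyl-8-methylidenebicyclo[7.2.0]undecane-4,5-diol | C=C1CC[C@@H](O)[C@](C)(O)CC[C@@H]2[C@@H]1CC2(C)C
F4 | step 8 | cyclic thiocarbonate of the (4R,5R)-diol | C=C1CC[C@H]2OC(=S)O[C@]2(C)CC[C@@H]3[C@@H]1CC3(C)C
F5 | step 3 | (1R,6R,Z)-3-(hydroxymethylidene)-7,7-dimethylbicyclo[4.2.0]octan-2-one | O=C1/C(=C\O)CC[C@@H]2[C@H]1CC2(C)C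
F6 | step 3 | (1R,6R)-3,7,7-trimethyl-2-oxobicyclo[4.2.0]octane-3-carbaldehyde (both C3 epimers) | O=C1C(C)(C=O)CC[C@@H]2[C@H]1CC2(C)C
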